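Ring A (the hydroxylated cyclohexene; carotenoid numbering, C1 = CMe2, C3 = carbinol) is opened across the two single bonds that flank its tetrasubstituted C5=C6 alkene: C4–C5 and C1–C6. With oxygen on C3, para to the chain-bearing C6, the ring is the adduct of an alkyne Diels–Alder reaction. The 2-silyloxydiene from mesityl oxide (C1–C4, gem-dimethyl terminus included) and but-2-ynal (C5, C6, the C5 methyl and C7) should give the whole carbocycle in one operation. Colvin homologation, enzymatic ketone reduction, Trost ynoate coupling and two Wittig condensations with the C10 dialdehyde complete the chain; ring B comes from safranal.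

Key step: step 2

Remark on the chemistry: the chain is numbered C7≡C8, C9=C10, C11=C12, C13=C14, C15=C15', with primed numbers for the ring B half. But-2-ynal, ethyl but-2-ynoate, safranal and (2E,4E,6E)-2,7-dimethylocta-2,4,6-trienedial are assumed to be purchasable.

Step 1
Reactants: 1 4-methylpent-3-en-2-one (mesityl oxide)
Product: 3 trimethyl[(4-methylpenta-1,3-dien-2-yl)oxy]silane, via lithium dienolate 2 (not isolated)
Conditions: LiN(iPr)2, THF, −78 °C; then Me3SiCl, −78 °C → rt; non-aqueous work-up, distillation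
Reagents that add atoms: chlorotrimethylsilane, C[Si](C)(C)Cl
Why: Kinetic deprotonation of the enone at the acetyl methyl group gives the cross-conjugated dienolate, and O-silylation (kinetic silyl enol ether formation) gives the 2-silyloxydiene.

Step 2
Reactants: 3 trimethyl[(4-methylpenta-1,3-dien-2-yl)oxy]silane; 4 but-2-ynal
Product: 5 2,6,6-trimethyl-4-[(trimethylsilyl)oxy]cyclohexa-1,4-diene-1-carbaldehyde
Conditions: PhMe, BHT (cat.), 100 °C, sealed tube, 3 in excess
Reagents that add atoms: none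
Why: Thermal normal-electron-demand [4+2] cycloaddition: the HOMO of the 2-silyloxydiene (largest coefficient on its CH2 terminus, the future C4) meets the LUMO of the ynal (largest coefficient on the methyl-bearing β-carbon, the future C5), so C4–C5 forms early and the crowded CMe2 terminus (C1) closes late onto the formyl-bearing carbon (C6) in a concerted but asynchronous transition state. The closest known reaction type is the Diels–Alder reaction of 2-silyloxy-1,3-dienes with acetylenic aldehydes, ketones and esters, which gives 1-silyloxycyclohexa-1,4-dienes. The one ring that closes, the six-membered ring A, closes by intermolecular suprafacial [4π+2π] cycloaddition, and because both new bonds end on the two alkyne carbons the C5=C6 double bond is formed in place and tetrasubstituted. No stereocentre is created: C3 leaves the step as a silyl enol ether, a masked ketone, and its configuration is set in step 4. The step needs "para" regioselectivity (silyloxy carbon 1,4 to the formyl-bearing carbon), which the matched donor (oxygen on C3) and acceptor (formyl on C6) secure; the silyloxy group also clashes with the Z-methyl group in the s-trans diene and so raises the share of the reactive s-cis conformer, and the quaternary C1 prevents aromatisation of the adduct. The temperature is held at 100 °C so that the 1,5-hydrogen shift of the Z-methyl diene does not compete.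

Step 3
Reactants: 5 2,6,6-trimethyl-4-[(trimethylsilyl)oxy]cyclohexa-1,4-diene-1-carbaldehyde
Product: 7 4-ethynyl-3,5,5-trimethylcyclohex-3-en-1-one, via silyl enol ether alkyne 6 (not isolated)
Conditions: Me3SiCHN2, n-BuLi, THF, −78 °C; then 5, −78 → 0 °C; then 0.5 M aq. HCl, 0 °C, short contact
Reagents that add atoms: (trimethylsilyl)diazomethane, C[Si](C)(C)C=[N+]=[N-]
Why: Colvin alkyne homologation (addition of the lithiated diazomethane to the hindered aldehyde, Peterson elimination, loss of N2 and 1,2-hydrogen shift of the alkylidene carbene) gives the terminal alkyne, and the cold dilute acid work-up cleaves the trimethylsilyl enol ether to the β,γ-unsaturated ketone before the double bond can move.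

Step 4
Reactants: 7 4-ethynyl-3,5,5-trimethylcyclohex-3-en-1-one
Product: 8 (1R)-4-ethynyl-3,5,5-trimethylcyclohex-3-en-1-ol
Conditions: (R)-selective ketoreductase (NADPH-dependent alcohol dehydrogenase, chosen from a panel screen), NADP+ (cat.), iPrOH (10 vol %), KH2PO4/K2HPO4 buffer pH 7.0, 30 °C
Reagents that add atoms: none
Why: Enzymatic ketone reduction by a ketoreductase, whose binding pocket distinguishes the CH2–CMe2 flank from the CH2–C(CH3)= flank and delivers hydride to one carbonyl face, should set the (R) carbinol centre (C3 of the target) at neutral pH, where the β,γ-enone does not isomerise.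

Step 5
Reactants: 8 (1R)-4-ethynyl-3,5,5-trimethylcyclohex-3-en-1-ol; 9 ethyl but-2-ynoate
Product: 10 ethyl (2E)-5-[(4R)-4-hydroxy-2,6,6-trimethylcyclohex-1-en-1-yl]-3-methylpent-2-en-4-ynoate
Conditions: Pd(OAc)2 (3 mol %), P(2,6-(MeO)2C6H3)3 (3 mol %), THF, rt
Reagents that add atoms: none
Why: Trost palladium-catalysed addition of a terminal alkyne to an alkynoate: the alkynylpalladium species adds cis across the ynoate and protonolysis leaves the alkynyl group and H on the same side, which fixes the C9=C10 bond as E (alkynyl trans to the ester) and tolerates the free hydroxyl.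

Step 6
Reactants: 10 ethyl (2E)-5-[(4R)-4-hydroxy-2,6,6-trimethylcyclohex-1-en-1-yl]-3-methylpent-2-en-4-ynoate
Product: 11 (2E)-5-[(4R)-4-hydroxy-2,6,6-trimethylcyclohex-1-en-1-yl]-3-methylpent-2-en-4-yn-1-ol
Conditions: iBu2AlH (3.5 equiv), CH2Cl2, −78 → 0 °C; aq. KNaC4H4O6 (potassium sodium tartrate) work-up
Reagents that add atoms: none
Why: 1,2-Reduction of the conjugated ester with iBu2AlH gives the allylic alcohol without touching the enyne, the ring hydroxyl only consuming one hydride as its alkoxide.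

Step 7
Reactants: 11 (2E)-5-[(4R)-4-hydroxy-2,6,6-trimethylcyclohex-1-en-1-yl]-3-methylpent-2-en-4-yn-1-ol
Product: 12 [(2E)-5-[(4R)-4-hydroxy-2,6,6-trimethylcyclohex-1-en-1-yl]-3-methylpent-2-en-4-yn-1-yl]triphenylphosphonium bromide
Conditions: PPh3·HBr (1.05 equiv), MeOH, 0 °C → rt, dark
Reagents that add atoms: triphenylphosphine hydrobromide, [Br-].[PH+](c1ccccc1)(c1ccccc1)c1ccccc1
Why: Phosphonium salt formation from an allylic alcohol with PPh3·HBr: only the primary allylic hydroxyl ionises and is captured by PPh3 at the unhindered terminus, while the secondary ring hydroxyl stays free.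

Step 8
Reactants: 13 safranal (2,6,6-trimethylcyclohexa-1,3-diene-1-carbaldehyde)
Product: 14 1-ethynyl-2,6,6-trimethylcyclohexa-1,3-diene
Conditions: Me3SiCHN2, n-BuLi, THF, −78 °C; then 13, −78 → 0 °C; water quench
Reagents that add atoms: (trimethylsilyl)diazomethane, C[Si](C)(C)C=[N+]=[N-]
Why: Colvin homologation of a non-enolisable conjugated aldehyde to the terminal alkyne leaves the ring diene of ring B untouched.

Step 9
Reactants: 14 1-ethynyl-2,6,6-trimethylcyclohexa-1,3-diene; 9 ethyl but-2-ynoate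
Product: 15 ethyl (2E)-3-methyl-5-(2,6,6-trimethylcyclohexa-1,3-dien-1-yl)pent-2-en-4-ynoate
Conditions: Pd(OAc)2 (3 mol %), P(2,6-(MeO)2C6H3)3 (3 mol %), THF, rt
Reagents that add atoms: none
Why: The same Trost alkyne–alkynoate addition as in step 5 sets the C9'=C10' bond as E by cis addition of alkynyl and H.

Step 10
Reactants: 15 ethyl (2E)-3-methyl-5-(2,6,6-trimethylcyclohexa-1,3-dien-1-yl)pent-2-en-4-ynoate
Product: 16 (2E)-3-methyl-5-(2,6,6-trimethylcyclohexa-1,3-dien-1-yl)pent-2-en-4-yn-1-ol
Conditions: iBu2AlH (2.5 equiv), CH2Cl2, −78 → 0 °C; aq. KNaC4H4O6 work-up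
Reagents that add atoms: none
Why: 1,2-Reduction of the conjugated ester with iBu2AlH gives the allylic alcohol.

Step 11
Reactants: 16 (2E)-3-methyl-5-(2,6,6-trimethylcyclohexa-1,3-dien-1-yl)pent-2-en-4-yn-1-ol
Product: 17 [(2E)-3-methyl-5-(2,6,6-trimethylcyclohexa-1,3-dien-1-yl)pent-2-en-4-yn-1-yl]triphenylphosphonium bromide
Conditions: PPh3·HBr (1.05 equiv), MeOH, 0 °C → rt, dark
Reagents that add atoms: triphenylphosphine hydrobromide, [Br-].[PH+](c1ccccc1)(c1ccccc1)c1ccccc1
Why: Phosphonium salt formation from the allylic alcohol with PPh3·HBr, as in step 7.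

Step 12
Reactants: 17 [(2E)-3-methyl-5-(2,6,6-trimethylcyclohexa-1,3-dien-1-yl)pent-2-en-4-yn-1-yl]triphenylphosphonium bromide; 18 (2E,4E,6E)-2,7-dimethylocta-2,4,6-trienedial (excess)
Product: 20 (2E,4E,6E,8E,10E)-2,7,11-trimethyl-13-(2,6,6-trimethylcyclohexa-1,3-dien-1-yl)trideca-2,4,6,8,10-pentaen-12-ynal, via ring B ylide 19 (not isolated)
Conditions: NaOMe (1.1 equiv), CH2Cl2/MeOH, 0 °C → rt, dark, slow addition to 18 (2 equiv); then EtOAc, 50 °C, dark
Reagents that add atoms: none
Why: Wittig olefination of one formyl group of the symmetric dialdehyde by the semi-stabilised allylic ylide forms C11'=C12'; the excess of dialdehyde should hold back double condensation, and the sterically strained Z isomer of the new bond should relax to E on gentle warming.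

Step 13
Reactants: 12 [(2E)-5-[(4R)-4-hydroxy-2,6,6-trimethylcyclohex-1-en-1-yl]-3-methylpent-2-en-4-yn-1-yl]triphenylphosphonium bromide; 20 (2E,4E,6E,8E,10E)-2,7,11-trimethyl-13-(2,6,6-trimethylcyclohexa-1,3-dien-1-yl)trideca-2,4,6,8,10-pentaen-12-ynal
Product: 22 (3R,all-E)-3',4',7,8,7',8'-hexadehydro-β,β-caroten-3-ol (CNP0250213.1), via ring A ylide 21 (not isolated)
Conditions: NaOMe (1.2 equiv), CH2Cl2/MeOH, 0 °C → rt, dark, Ar; then EtOH, 50 °C, dark; crystallisation
Reagents that add atoms: none
Why: Wittig olefination forms C11=C12 and completes the C40 chain with the free C3 hydroxyl tolerated, and mild warming in the dark should turn the hindered Z isomer of the new bond into E without disturbing the enyne geometry or the C3 stereocentre.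

Compound list
1 | 4-methylpent-3-en-2-one (mesityl oxide) | CC(=O)C=C(C)C | starting material
2 | lithium 4-methylpenta-1,3-dien-2-olate | C=C(O[Li])C=C(C)C | intermediate
3 | trimethyl[(4-methylpenta-1,3-dien-2-yl)oxy]silane | C=C(O[Si](C)(C)C)C=C(C)C | intermediate
4 | but-2-ynal | CC#CC=O | starting material
5 | 2,6,6-trimethyl-4-[(trimethylsilyl)oxy]cyclohexa-1,4-diene-1-carbaldehyde | O=CC1=C(C)CC(O[Si](C)(C)C)=CC1(C)C | intermediate
6 | [(4-ethynyl-3,3,5-trimethylcyclohexa-1,4-dien-1-yl)oxy]trimethylsilane | C#CC1=C(C)CC(O[Si](C)(C)C)=CC1(C)C | intermediate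
7 | 4-ethynyl-3,5,5-trimethylcyclohex-3-en-1-one | O=C1CC(C)=C(C#C)C(C)(C)C1 | intermediate
8 | (1R)-4-ethynyl-3,5,5-trimethylcyclohex-3-en-1-ol | C#CC1=C(C)C[C@@H](O)CC1(C)C | intermediate
9 | ethyl but-2-ynoate | CC#CC(=O)OCC | starting material
10 | ethyl (2E)-5-[(4R)-4-hydroxy-2,6,6-trimethylcyclohex-1-en-1-yl]-3-methylpent-2-en-4-ynoate | CCOC(=O)/C=C(\C)C#CC1=C(C)C[C@@H](O)CC1(C)C | intermediate
11 | (2E)-5-[(4R)-4-hydroxy-2,6,6-trimethylcyclohex-1-en-1-yl]-3-methylpent-2-en-4-yn-1-ol | OC/C=C(\C)C#CC1=C(C)C[C@@H](O)CC1(C)C | intermediate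
12 | [(2E)-5-[(4R)-4-hydroxy-2,6,6-trimethylcyclohex-1-en-1-yl]-3-methylpent-2-en-4-yn-1-yl]triphenylphosphonium bromide | C(/C=C(\C)C#CC1=C(C)C[C@@H](O)CC1(C)C)[P+](c1ccccc1)(c1ccccc1)c1ccccc1.[Br-] | intermediate
13 | safranal (2,6,6-trimethylcyclohexa-1,3-diene-1-carbaldehyde) | CC1=C(C=O)C(C)(C)CC=C1 | starting material
14 | 1-ethynyl-2,6,6-trimethylcyclohexa-1,3-diene | CC1=C(C#C)C(C)(C)CC=C1 | intermediate
15 | ethyl (2E)-3-methyl-5-(2,6,6-trimethylcyclohexa-1,3-dien-1-yl)pent-2-en-4-ynoate | CCOC(=O)/C=C(\C)C#CC1=C(C)C=CCC1(C)C | intermediate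
16 | (2E)-3-methyl-5-(2,6,6-trimethylcyclohexa-1,3-dien-1-yl)pent-2-en-4-yn-1-ol | OC/C=C(\C)C#CC1=C(C)C=CCC1(C)C | intermediate
17 | [(2E)-3-methyl-5-(2,6,6-trimethylcyclohexa-1,3-dien-1-yl)pent-2-en-4-yn-1-yl]triphenylphosphonium bromide | C(/C=C(\C)C#CC1=C(C)C=CCC1(C)C)[P+](c1ccccc1)(c1ccccc1)c1ccccc1.[Br-] | intermediate
18 | (2E,4E,6E)-2,7-dimethylocta-2,4,6-trienedial | O=C/C(C)=C/C=C/C=C(C)/C=O | starting material
19 | triphenylphosphonium ylide of 17 (carbanion on C11') | [CH-](/C=C(\C)C#CC1=C(C)C=CCC1(C)C)[P+](c1ccccc1)(c1ccccc1)c1ccccc1 | intermediate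
20 | (2E,4E,6E,8E,10E)-2,7,11-trimethyl-13-(2,6,6-trimethylcyclohexa-1,3-dien-1-yl)trideca-2,4,6,8,10-pentaen-12-ynal | CC1=C(C#C/C(C)=C/C=C/C(C)=C/C=C/C=C(C)/C=O)C(C)(C)CC=C1 | intermediate
21 | triphenylphosphonium ylide of 12 (carbanion on C11) | [CH-](/C=C(\C)C#CC1=C(C)C[C@@H](O)CC1(C)C)[P+](c1ccccc1)(c1ccccc1)c1ccccc1 | intermediate
22 | (3R,all-E)-3',4',7,8,7',8'-hexadehydro-β,β-caroten-3-ol (CNP0250213.1) | CC1=C(C#C/C(C)=C/C=C/C(C)=C/C=C/C=C(C)/C=C/C=C(\C)C#CC2=C(C)C[C@@H](O)CC2(C)C)C(C)(C)CC=C1 | target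

Total step count: 13.
Longest linear sequence: 8 steps (steps 1, 2, 3, 4, 5, 6, 7 and 13).

Steps most likely to fail

Step 2. The cycloaddition may stall because the CMe2 terminus must close onto a fully substituted alkyne carbon; meanwhile the diene can be drained by 1,5-hydrogen shift and the ynal by polymerisation. The fallback sets out from 1 and returns at 7, building the same ring by a classical Michael addition–aldol condensation instead of a cycloaddition. Mesityl oxide 1 and ethyl acetoacetate (NaOEt, EtOH, reflux) should give ethyl 2,6,6-trimethyl-4-oxocyclohex-2-ene-1-carboxylate F1. Ketalisation with ethane-1,2-diol (TsOH, benzene, water separator) should move the double bond into conjugation with the ester and give ethyl 7,9,9-trimethyl-1,4-dioxaspiro[4.5]dec-7-ene-8-carboxylate F2. Reduction with iBu2AlH gives (7,9,9-trimethyl-1,4-dioxaspiro[4.5]dec-7-en-8-yl)methanol F3, and MnO2 gives 7,9,9-trimethyl-1,4-dioxaspiro[4.5]dec-7-ene-8-carbaldehyde F4. Lithiated (trimethylsilyl)diazomethane then gives 8-ethynyl-7,9,9-trimethyl-1,4-dioxaspiro[4.5]dec-7-ene F5, and brief treatment with pyridinium tosylate in wet acetone releases ketone 7.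

Step 4. The enzyme may deliver hydride to both carbonyl faces because the two methylene flanks differ only at the next atom, and the double bond may drift into conjugation with the ketone during a slow reduction. The fallback sets out from 7 and returns at 8, replacing asymmetric reduction by kinetic resolution. NaBH4 with CeCl3·7H2O (MeOH, −20 °C) gives racemic 4-ethynyl-3,5,5-trimethylcyclohex-3-en-1-ol F6. Lipase-catalysed acylation (Amano lipase PS, vinyl acetate, tert-butyl methyl ether, 30 °C, stopped near half conversion) should acetylate the (R)-enantiomer preferentially to (1R)-4-ethynyl-3,5,5-trimethylcyclohex-3-en-1-yl acetate F7 and leave (1S)-4-ethynyl-3,5,5-trimethylcyclohex-3-en-1-ol F8, which is removed by chromatography. Methanolysis of F7 (K2CO3, MeOH) gives 8.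

Step 13 (step 12 shares the risk). The allylic ylide is delocalised onto the propargylic C9, so rotation about C9–C10 may erode the E geometry set in step 5, and Z isomers may form at the new double bond. The fallback sets out from 11 and 20 and returns at 22, reversing the polarity so that no carbanion is generated next to the enyne of ring A. MnO2 (CH2Cl2, rt) oxidises only the allylic hydroxyl of 11 to (2E)-5-[(4R)-4-hydroxy-2,6,6-trimethylcyclohex-1-en-1-yl]-3-methylpent-2-en-4-ynal F9. NaBH4 (MeOH/THF, 0 °C) reduces 20 to (2E,4E,6E,8E,10E)-2,7,11-trimethyl-13-(2,6,6-trimethylcyclohexa-1,3-dien-1-yl)trideca-2,4,6,8,10-pentaen-12-yn-1-ol F10. PPh3·HBr gives [(2E,4E,6E,8E,10E)-2,7,11-trimethyl-13-(2,6,6-trimethylcyclohexa-1,3-dien-1-yl)trideca-2,4,6,8,10-pentaen-12-yn-1-yl]triphenylphosphonium bromide F11. Its ylide F12 (NaOMe, CH2Cl2/MeOH, 0 °C, dark), whose carbanion sits on C12 within the ordinary polyene, condenses with F9 to form the same C11=C12 bond and give 22.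

Further compounds
F1 | step 2 | ethyl 2,6,6-trimethyl-4-oxocyclohex-2-ene-1-carboxylate (racemic) | CCOC(=O)C1C(C)=CC(=O)CC1(C)C
F2 | step 2 | ethyl 7,9,9-trimethyl-1,4-dioxaspiro[4.5]dec-7-ene-8-carboxylate | CCOC(=O)C1=C(C)CC2(OCCO2)CC1(C)C
F3 | step 2 | (7,9,9-trimethyl-1,4-dioxaspiro[4.5]dec-7-en-8-yl)methanol | OCC1=C(C)CC2(OCCO2)CC1(C)C
F4 | step 2 | 7,9,9-trimethyl-1,4-dioxaspiro[4.5]dec-7-ene-8-carbaldehyde | O=CC1=C(C)CC2(OCCO2)CC1(C)C
F5 | step 2 | 8-ethynyl-7,9,9-trimethyl-1,4-dioxaspiro[4.5]dec-7-ene | C#CC1=C(C)CC2(OCCO2)CC1(C)C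
F6 | step 4 | racemic 4-ethynyl-3,5,5-trimethylcyclohex-3-en-1-ol | C#CC1=C(C)CC(O)CC1(C)C
F7 | step 4 | (1R)-4-ethynyl-3,5,5-trimethylcyclohex-3-en-1-yl acetate | C#CC1=C(C)C[C@@H](OC(C)=O)CC1(C)C
F8 | step 4 | (1S)-4-ethynyl-3,5,5-trimethylcyclohex-3-en-1-ol | C#CC1=C(C)C[C@H](O)CC1(C)C
F9 | step 13 | (2E)-5-[(4R)-4-hydroxy-2,6,6-trimethylcyclohex-1-en-1-yl]-3-methylpent-2-en-4-ynal | O=C/C=C(\C)C#CC1=C(C)C[C@@H](O)CC1(C)C
F10 | step 13 | (2E,4E,6E,8E,10E)-2,7,11-trimethyl-13-(2,6,6-trimethylcyclohexa-1,3-dien-1-yl)trideca-2,4,6,8,10-pentaen-12-yn-1-ol | CC1=C(C#C/C(C)=C/C=C/C(C)=C/C=C/C=C(C)/CO)C(C)(C)CC=C1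
F11 | step 13 | [(2E,4E,6E,8E,10E)-2,7,11-trimethyl-13-(2,6,6-trimethylcyclohexa-1,3-dien-1-yl)trideca-2,4,6,8,10-pentaen-12-yn-1-yl]triphenylphosphonium bromide | CC1=C(C#C/C(C)=C/C=C/C(C)=C/C=C/C=C(C)/C[P+](c2ccccc2)(c2ccccc2)c2ccccc2)C(C)(C)CC=C1.[Br-]
F12 | step 13 | triphenylphosphonium ylide of F11 (carbanion on C12) | CC1=C(C#C/C(C)=C/C=C/C(C)=C/C=C/C=C(C)/[CH-][P+](c2ccccc2)(c2ccccc2)c2ccccc2)C(C)(C)CC=C1
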